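The butenolide (O, C15, C14, C13, C16; labdane numbering) is cut at C14–C15 and C13–C16 into a terminal alkyne (C13≡C14), formaldehyde (C15) and carbon monoxide (C16). A nickel-mediated hetero-Pauson–Khand (2+2+1) union of the three components closes the lactone in one operation; it exploits that C13 is the only substituted ring carbon, so the terminal alkyne fixes the regiochemistry. Its precursor is the complete bis-silylated trans-decalin with a but-3-ynyl chain on C9, built by an epoxide-initiated, allylsilane-terminated bicyclisation in which one Sharpless epoxide relays its configuration to C4, C5, C9 and C10; the axial C7 hydroxyl follows by allylic oxidation.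

Key step: step 12

Remark: positions C1–C20 and rings A and B follow labdane numbering (C19 is the axial CH2O on C4, C17 the exocyclic methylene carbon, C15 and C16 the lactone CH2 and C=O); pent-4-ynal is taken as purchased and formaldehyde is used as the monomer cracked from paraformaldehyde.

Step 1
Reactants: 1 pent-4-ynal; 2 isopropenylmagnesium bromide
Product: 3 2-methylhept-1-en-6-yn-3-ol (racemic)
Conditions: THF, −78 °C; aq. NH4Cl
Reagents that add atoms: none
Why: 1,2-addition of the alkenyl Grignard reagent to the aldehyde at −78 °C should outpace deprotonation of the alkyne C–H (Grignard addition), and the racemic carbinol centre is erased in step 2.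

Step 2
Reactants: 3 2-methylhept-1-en-6-yn-3-ol; 4 trimethyl orthoacetate
Product: 6 methyl (4E)-4-methylnon-4-en-8-ynoate, via ketene acetal 5 (not isolated)
Conditions: MeC(OMe)3 (excess), EtCO2H (cat.), 110 °C, MeOH distilled off
Reagents that add atoms: none
Why: Johnson–Claisen orthoester rearrangement, in which the mixed ketene acetal rearranges through a chair transition state with the butynyl chain equatorial and so gives the (E)-trisubstituted C5=C10 alkene needed later for the trans ring fusion.

Step 3
Reactants: 6 methyl (4E)-4-methylnon-4-en-8-ynoate; 7 [(trimethylsilyl)methyl]magnesium chloride; 8 acrolein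
Product: 11 methyl (4E,8Z)-4-methyl-12-oxo-8-[(trimethylsilyl)methyl]dodeca-4,8-dienoate, via alkenylcopper 9 (not isolated), via silyl enol ether 10 (not isolated)
Conditions: 7 (1.5 equiv), CuBr·SMe2 (1.5 equiv), LiBr, Et2O/Me2S, −40 → −10 °C; then 8, Me3SiCl, THF, −78 → −30 °C; aq. NH4Cl/AcOH
Reagents that add atoms: none
Why: syn-carbocupration of the terminal alkyne puts CH2SiMe3 on the internal carbon and copper on the terminus, and Me3SiCl-accelerated conjugate addition of the alkenylcopper to acrolein proceeds with retention, so C17 and C11 end up cis (carbocupration then 1,4-addition, enol ether hydrolysed on work-up); the saturated ester is inert to the organocopper reagent.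

Step 4
Reactants: 11 methyl (4E,8Z)-4-methyl-12-oxo-8-[(trimethylsilyl)methyl]dodeca-4,8-dienoate; 12 dimethyl (1-diazo-2-oxopropyl)phosphonate
Product: 13 methyl (4E,8Z)-4-methyl-8-[(trimethylsilyl)methyl]trideca-4,8-dien-12-ynoate
Conditions: K2CO3, MeOH, 0 °C → rt
Reagents that add atoms: none
Why: Seyferth–Gilbert homologation in the Ohira–Bestmann variant turns the aldehyde into the terminal alkyne C13≡C14 under conditions that the methyl ester, the alkenes and the allylsilane tolerate.

Step 5
Reactants: 13 methyl (4E,8Z)-4-methyl-8-[(trimethylsilyl)methyl]trideca-4,8-dien-12-ynoate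
Product: 14 (4E,8Z)-4-methyl-8-[(trimethylsilyl)methyl]trideca-4,8-dien-12-ynal
Conditions: i-Bu2AlH (1.1 equiv), CH2Cl2, −78 °C; aq. potassium sodium tartrate
Reagents that add atoms: none
Why: partial ester reduction, in which the tetrahedral aluminium hemiacetal is stable at −78 °C and releases the aldehyde only on work-up, while alkyne and allylsilane are inert.

Step 6
Reactants: 14 (4E,8Z)-4-methyl-8-[(trimethylsilyl)methyl]trideca-4,8-dien-12-ynal; 15 methyl 2-[bis(2,2,2-trifluoroethoxy)phosphoryl]propanoate
Product: 16 methyl (2Z,6E,10Z)-2,6-dimethyl-10-[(trimethylsilyl)methyl]pentadeca-2,6,10-trien-14-ynoate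
Conditions: KN(SiMe3)2, 18-crown-6, THF, −78 °C
Reagents that add atoms: none
Why: Still–Gennari olefination, in which the electron-poor phosphonate eliminates fast from the kinetic adduct and gives the (Z)-enoate, placing the future C19 cis to the chain.

Step 7
Reactants: 16 methyl (2Z,6E,10Z)-2,6-dimethyl-10-[(trimethylsilyl)methyl]pentadeca-2,6,10-trien-14-ynoate
Product: 17 (2Z,6E,10Z)-2,6-dimethyl-10-[(trimethylsilyl)methyl]pentadeca-2,6,10-trien-14-yn-1-ol
Conditions: i-Bu2AlH (2.5 equiv), CH2Cl2, −78 → 0 °C; aq. potassium sodium tartrate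
Reagents that add atoms: none
Why: 1,2-reduction of the enoate by the aluminium hydride gives the allylic alcohol without changing the alkene geometry (ester reduction).

Step 8
Reactants: 17 (2Z,6E,10Z)-2,6-dimethyl-10-[(trimethylsilyl)methyl]pentadeca-2,6,10-trien-14-yn-1-ol
Product: 18 [(2S,3R)-2-methyl-3-{(3E,7Z)-3-methyl-7-[(trimethylsilyl)methyl]dodeca-3,7-dien-11-yn-1-yl}oxiran-2-yl]methanol
Conditions: Ti(OiPr)4 (20 mol%), L-(+)-diethyl tartrate (24 mol%), t-BuOOH, 4 Å MS, CH2Cl2, −20 °C
Reagents that add atoms: tert-butyl hydroperoxide, CC(C)(C)OO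
Why: Sharpless asymmetric epoxidation, in which the titanium tartrate delivers oxygen only to the alkene of the bound allylic alcohol and L-(+)-tartrate should give the (2S,3R)-epoxide by the same facial rule that gives (2S,3S)-epoxygeraniol, which sets C3 and the absolute sense of all later centres.

Step 9
Reactants: 18 [(2S,3R)-2-methyl-3-{(3E,7Z)-3-methyl-7-[(trimethylsilyl)methyl]dodeca-3,7-dien-11-yn-1-yl}oxiran-2-yl]methanol
Product: 19 tert-butyl{[(2S,3R)-2-methyl-3-{(3E,7Z)-3-methyl-7-[(trimethylsilyl)methyl]dodeca-3,7-dien-11-yn-1-yl}oxiran-2-yl]methoxy}dimethylsilane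
Conditions: TBSCl, imidazole, DMF, 0 °C → rt
Reagents that add atoms: tert-butyldimethylsilyl chloride (TBSCl), CC(C)(C)[Si](C)(C)Cl
Why: silyl ether formation under mild base masks the primary hydroxyl, which would otherwise steer the Lewis acid of step 10 to the wrong epoxide carbon, and avoids Payne rearrangement.

Step 10
Reactants: 19 tert-butyl{[(2S,3R)-2-methyl-3-{(3E,7Z)-3-methyl-7-[(trimethylsilyl)methyl]dodeca-3,7-dien-11-yn-1-yl}oxiran-2-yl]methoxy}dimethylsilane
Product: 20 (3R,4R,5S,9R,10S)-19-[(tert-butyldimethylsilyl)oxy]-15,16-dinorlabd-8(17)-en-13-yn-3-ol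
Conditions: MeAlCl2 (2 equiv), CH2Cl2, −78 °C; aq. NaHCO3
Reagents that add atoms: none
Why: epoxide-initiated, allylsilane-terminated cation–olefin bicyclisation, in which C5=C10 attacks the activated tertiary C4 anti to oxygen (inversion, so the cis CH2OTBS becomes axial and 3-OH equatorial), chair–chair folding of the (E)-alkene gives the trans fusion at C5 and C10, C9 of the (Z)-allylsilane takes the C10 cation with its chain equatorial, and loss of Me3Si gives only the C8(17) methylene.

Step 11
Reactants: 20 (3R,4R,5S,9R,10S)-19-[(tert-butyldimethylsilyl)oxy]-15,16-dinorlabd-8(17)-en-13-yn-3-ol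
Product: 21 (3R,4R,5S,9R,10S)-3,19-bis[(tert-butyldimethylsilyl)oxy]-15,16-dinorlabd-8(17)-en-13-yne
Conditions: TBSOTf, 2,6-lutidine, CH2Cl2, −78 → 0 °C
Reagents that add atoms: tert-butyldimethylsilyl trifluoromethanesulfonate (TBSOTf), CC(C)(C)[Si](C)(C)OS(=O)(=O)C(F)(F)F
Why: the hindered equatorial 3-OH is silylated by the reactive silyl triflate (silyl ether formation) so that no free hydroxyl enters the nickel step.

Step 12
Reactants: 21 (3R,4R,5S,9R,10S)-3,19-bis[(tert-butyldimethylsilyl)oxy]-15,16-dinorlabd-8(17)-en-13-yne; 22 formaldehyde; 23 carbon monoxide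
Product: 26 (3R,4R,5S,9R,10S)-3,19-bis[(tert-butyldimethylsilyl)oxy]labda-8(17),13-dien-16,15-olide, via oxanickelacyclopentene 24 (not isolated), via acylnickel complex 25 (not isolated)
Conditions: Ni(cod)2 (1.2 equiv), PCy3 (1.2 equiv), CH2O (3 equiv), toluene/THF, −30 °C → rt, 21 added slowly; then CO (1 atm), rt
Reagents that add atoms: none
Why: Proposed new method: zerovalent nickel carrying PCy3 should couple the terminal alkyne and formaldehyde oxidatively to the oxanickelacyclopentene 24 (C14–C15 bond), CO then inserts into the Ni–C13 bond to give the acyl complex 25, and C(acyl)–O reductive elimination releases the butenolide (C13–C16 and C16–O bonds) while nickel is retired as its carbonyl complex, hence the stoichiometric metal. The closest known reaction types are the intramolecular hetero-Pauson–Khand reaction of ynals (with Cp2Ti(PMe3)2, Mo(CO)6 or Ru3(CO)12), the Ru3(CO)12-catalysed intermolecular (2+2+1) union of activated ketones, alkynes and CO, and the carbonylation of isolated oxanickelacyclopentenes from internal alkynes and aryl aldehydes to butenolides; the combination of formaldehyde, an unactivated terminal alkyne and CO is not precedented. The five-membered lactone is closed as a (2+2+1) cycloaddition in which the ring oxygen, C15 and C16 are assembled on the metal, the last bond (C16–O) forming by reductive elimination from the six-membered nickelacycle. No stereocentre is created and the ring fixes the alkene geometry. The step needs regioselectivity, which should follow because oxidative cyclisation of a terminal alkyne forms the new C–C bond at the unsubstituted, more nucleophilic terminus (C14) and leaves nickel, and later the carbonyl, on the substituted C13; it also needs chemoselectivity over alkyne oligomerisation and over the C8(17) alkene, addressed by slow addition of 21 to the preformed nickel–formaldehyde complex and by the inertness of the hindered 1,1-disubstituted alkene, with both oxygens silylated so that no O–H protonates the nickelacycle.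

Step 13
Reactants: 26 (3R,4R,5S,9R,10S)-3,19-bis[(tert-butyldimethylsilyl)oxy]labda-8(17),13-dien-16,15-olide
Product: 27 (3R,4R,5S,7S,9S,10S)-3,19-bis[(tert-butyldimethylsilyl)oxy]-7-hydroxylabda-8(17),13-dien-16,15-olide
Conditions: SeO2 (0.5 equiv), t-BuOOH (3 equiv), CH2Cl2, 0 °C → rt
Reagents that add atoms: selenium dioxide, O=[Se]=O; tert-butyl hydroperoxide, CC(C)(C)OO
Why: allylic oxidation with SeO2 (ene reaction at C17 with loss of the axial 7-H, then [2,3]-sigmatropic shift) should return the exocyclic alkene and place oxygen axially on C7, on the face opposite the C10 methyl, with the CH2 position preferred over the tertiary C9–H and the electron-poor butenolide alkene left alone.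

Step 14
Reactants: 27 (3R,4R,5S,7S,9S,10S)-3,19-bis[(tert-butyldimethylsilyl)oxy]-7-hydroxylabda-8(17),13-dien-16,15-olide
Product: 28 (3R,4R,5S,7S,9S,10S)-3,7,19-trihydroxylabda-8(17),13-dien-16,15-olide (CNP0280530.2)
Conditions: HF·pyridine, pyridine/THF, 0 °C → rt
Reagents that add atoms: none
Why: fluoride-mediated desilylation should cleave both silyl ethers under buffered conditions that leave the butenolide, the allylic alcohol and the exocyclic alkene untouched.

Compound list
1 | pent-4-ynal | C#CCCC=O | starting material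
2 | isopropenylmagnesium bromide | C=C(C)[Mg]Br | starting material
3 | 2-methylhept-1-en-6-yn-3-ol (racemic) | C=C(C)C(O)CCC#C | intermediate
4 | trimethyl orthoacetate | CC(OC)(OC)OC | starting material
5 | ketene acetal 3-[(1-methoxyethenyl)oxy]-2-methylhept-1-en-6-yne (not isolated) | C=C(OC)OC(CCC#C)C(C)=C | intermediate
6 | methyl (4E)-4-methylnon-4-en-8-ynoate | COC(=O)CC/C(C)=C/CCC#C | intermediate
7 | [(trimethylsilyl)methyl]magnesium chloride | C[Si](C)(C)C[Mg]Cl | starting material
8 | acrolein | C=CC=O | starting material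
9 | alkenylcopper, methyl (4E,8Z)-9-cuprio-4-methyl-8-[(trimethylsilyl)methyl]nona-4,8-dienoate (not isolated) | COC(=O)CC/C(C)=C/CC/C(C[Si](C)(C)C)=C/[Cu] | intermediate
10 | silyl enol ether, methyl (4E,8Z)-4-methyl-8-[(trimethylsilyl)methyl]-12-[(trimethylsilyl)oxy]dodeca-4,8,11-trienoate (not isolated) | COC(=O)CC/C(C)=C/CC/C(C[Si](C)(C)C)=C/CC=CO[Si](C)(C)C | intermediate
11 | methyl (4E,8Z)-4-methyl-12-oxo-8-[(trimethylsilyl)methyl]dodeca-4,8-dienoate | COC(=O)CC/C(C)=C/CC/C(C[Si](C)(C)C)=C/CCC=O | intermediate
12 | dimethyl (1-diazo-2-oxopropyl)phosphonate | COP(=O)(OC)C(=[N+]=[N-])C(C)=O | starting material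
13 | methyl (4E,8Z)-4-methyl-8-[(trimethylsilyl)methyl]trideca-4,8-dien-12-ynoate | COC(=O)CC/C(C)=C/CC/C(C[Si](C)(C)C)=C/CCC#C | intermediate
14 | (4E,8Z)-4-methyl-8-[(trimethylsilyl)methyl]trideca-4,8-dien-12-ynal | O=CCC/C(C)=C/CC/C(C[Si](C)(C)C)=C/CCC#C | intermediate
15 | methyl 2-[bis(2,2,2-trifluoroethoxy)phosphoryl]propanoate | COC(=O)C(C)P(=O)(OCC(F)(F)F)OCC(F)(F)F | starting material
16 | methyl (2Z,6E,10Z)-2,6-dimethyl-10-[(trimethylsilyl)methyl]pentadeca-2,6,10-trien-14-ynoate | COC(=O)/C(C)=C\CC/C(C)=C/CC/C(C[Si](C)(C)C)=C/CCC#C | intermediate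
17 | (2Z,6E,10Z)-2,6-dimethyl-10-[(trimethylsilyl)methyl]pentadeca-2,6,10-trien-14-yn-1-ol | OC/C(C)=C\CC/C(C)=C/CC/C(C[Si](C)(C)C)=C/CCC#C | intermediate
18 | [(2S,3R)-2-methyl-3-{(3E,7Z)-3-methyl-7-[(trimethylsilyl)methyl]dodeca-3,7-dien-11-yn-1-yl}oxiran-2-yl]methanol | OC[C@]1(C)O[C@@H]1CC/C(C)=C/CC/C(C[Si](C)(C)C)=C/CCC#C | intermediate
19 | tert-butyl{[(2S,3R)-2-methyl-3-{(3E,7Z)-3-methyl-7-[(trimethylsilyl)methyl]dodeca-3,7-dien-11-yn-1-yl}oxiran-2-yl]methoxy}dimethylsilane | CC(C)(C)[Si](C)(C)OC[C@]1(C)O[C@@H]1CC/C(C)=C/CC/C(C[Si](C)(C)C)=C/CCC#C | intermediate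
20 | (3R,4R,5S,9R,10S)-19-[(tert-butyldimethylsilyl)oxy]-15,16-dinorlabd-8(17)-en-13-yn-3-ol (trans-decalin; 3-OH equatorial; CH2OTBS axial on C4 and cis to the C10 methyl; but-3-ynyl chain equatorial on C9) | C=C1[C@@H](CCC#C)[C@]2(C)CC[C@@H](O)[C@@](C)(CO[Si](C)(C)C(C)(C)C)[C@H]2CC1 | intermediate
21 | (3R,4R,5S,9R,10S)-3,19-bis[(tert-butyldimethylsilyl)oxy]-15,16-dinorlabd-8(17)-en-13-yne | C=C1[C@@H](CCC#C)[C@]2(C)CC[C@@H](O[Si](C)(C)C(C)(C)C)[C@@](C)(CO[Si](C)(C)C(C)(C)C)[C@H]2CC1 | intermediate
22 | formaldehyde | C=O | starting material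
23 | carbon monoxide | [C-]#[O+] | starting material
24 | oxanickelacyclopentene (ring Ni–O–C15H2–C14H=C13, PCy3 on nickel) (not isolated) | C=C1[C@@H](CCC3=CCO[Ni-]3[P+](C4CCCCC4)(C4CCCCC4)C4CCCCC4)[C@]2(C)CC[C@@H](O[Si](C)(C)C(C)(C)C)[C@@](C)(CO[Si](C)(C)C(C)(C)C)[C@H]2CC1 | intermediate
25 | acylnickel complex (six-membered ring Ni–C16(=O)–C13=C14H–C15H2–O, PCy3 on nickel) (not isolated) | C=C1[C@@H](CCC3=CCO[Ni-]([P+](C4CCCCC4)(C4CCCCC4)C4CCCCC4)C3=O)[C@]2(C)CC[C@@H](O[Si](C)(C)C(C)(C)C)[C@@](C)(CO[Si](C)(C)C(C)(C)C)[C@H]2CC1 | intermediate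
26 | (3R,4R,5S,9R,10S)-3,19-bis[(tert-butyldimethylsilyl)oxy]labda-8(17),13-dien-16,15-olide | C=C1[C@@H](CCC2=CCOC2=O)[C@]2(C)CC[C@@H](O[Si](C)(C)C(C)(C)C)[C@@](C)(CO[Si](C)(C)C(C)(C)C)[C@H]2CC1 | intermediate
27 | (3R,4R,5S,7S,9S,10S)-3,19-bis[(tert-butyldimethylsilyl)oxy]-7-hydroxylabda-8(17),13-dien-16,15-olide (7-OH axial) | C=C1[C@@H](CCC2=CCOC2=O)[C@]2(C)CC[C@@H](O[Si](C)(C)C(C)(C)C)[C@@](C)(CO[Si](C)(C)C(C)(C)C)[C@H]2C[C@@H]1O | intermediate
28 | (3R,4R,5S,7S,9S,10S)-3,7,19-trihydroxylabda-8(17),13-dien-16,15-olide (CNP0280530.2) | C=C1[C@@H](CCC2=CCOC2=O)[C@]2(C)CC[C@@H](O)[C@@](C)(CO)[C@H]2C[C@@H]1O | target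

Total step count: 14
Longest linear sequence: 14 steps (1 to 28)

Steps most likely to fail (the bicyclisation of step 10 is ranked just behind these three, because epoxide-initiated, allylsilane-terminated cyclisations of this substrate class are established):

Step 12 (Proposed new method). Nickel-mediated oligomerisation of the terminal alkyne may outrun its oxidative coupling with formaldehyde, or carbonyl insertion may fail to turn the metallacycle over. The fallback uses known chemistry, sets out from 21 and comes back at 26. Lithiation of 21 (n-BuLi, THF, −78 °C) and addition to paraformaldehyde should give the propargylic alcohol F1 (C14–C15 bond). Alkoxide-directed trans-hydroalumination with NaAlH2(OCH2CH2OMe)2 followed by iodine should give the (Z)-iodo allylic alcohol F2 with iodine on C13. Carbonylative lactonisation (PdCl2(PPh3)2, CO 1 atm, K2CO3, THF, 50 °C) should then close the butenolide 26 (C13–C16 bond). The two ring bonds are made in separate operations in this variant.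

Step 3. The alkenylcopper may be lost by protonation, and acrolein may polymerise, under the Lewis acidic conditions of the conjugate addition. The fallback sets out from 6, passes through alkenylcopper 9 and comes back at 11, replacing the conjugate addition by a cross-coupling. Quenching 9 with iodine (1.0 equiv, −78 °C) should give the alkenyl iodide F3 with retention. Negishi coupling with commercial [2-(1,3-dioxolan-2-yl)ethyl]zinc bromide (PdCl2(dppf), THF, rt) should give the dioxolane acetal F4. Transacetalisation (pyridinium p-toluenesulfonate, wet acetone, 50 °C), mild enough for the allylsilane, should return aldehyde 11.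

Step 13. The new allylic alcohol may be over-oxidised to the enone, and facial selectivity in the oxygen transfer may be incomplete. The fallback sets out from 26 and comes back at 27 by oxidation to the ketone and catalyst-controlled reduction. SeO2/t-BuOOH in excess followed by Dess–Martin periodinane on the crude mixture should converge on the enone F5. 1,2-Reduction with the (R)-2-methyl-CBS-oxazaborolidine and catecholborane (toluene, −78 °C) should deliver hydride to the equatorial face of C7 and give the axial (7S) alcohol 27, with the butenolide inert to the borane.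

Further compounds
F1 | step 12 | (3R,4R,5S,9R,10S)-3,19-bis[(tert-butyldimethylsilyl)oxy]-16-norlabd-8(17)-en-13-yn-15-ol | C=C1[C@@H](CCC#CCO)[C@]2(C)CC[C@@H](O[Si](C)(C)C(C)(C)C)[C@@](C)(CO[Si](C)(C)C(C)(C)C)[C@H]2CC1
F2 | step 12 | (3R,4R,5S,9R,10S,13Z)-3,19-bis[(tert-butyldimethylsilyl)oxy]-13-iodo-16-norlabda-8(17),13-dien-15-ol | C=C1[C@@H](CC/C(I)=C/CO)[C@]2(C)CC[C@@H](O[Si](C)(C)C(C)(C)C)[C@@](C)(CO[Si](C)(C)C(C)(C)C)[C@H]2CC1
F3 | step 3 | methyl (4E,8Z)-9-iodo-4-methyl-8-[(trimethylsilyl)methyl]nona-4,8-dienoate | COC(=O)CC/C(C)=C/CC/C(C[Si](C)(C)C)=C/I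
F4 | step 3 | methyl (4E,8Z)-11-(1,3-dioxolan-2-yl)-4-methyl-8-[(trimethylsilyl)methyl]undeca-4,8-dienoate | COC(=O)CC/C(C)=C/CC/C(C[Si](C)(C)C)=C/CCC1OCCO1
F5 | step 13 | (3R,4R,5S,9S,10R)-3,19-bis[(tert-butyldimethylsilyl)oxy]-7-oxolabda-8(17),13-dien-16,15-olide | C=C1[C@@H](CCC2=CCOC2=O)[C@]2(C)CC[C@@H](O[Si](C)(C)C(C)(C)C)[C@@](C)(CO[Si](C)(C)C(C)(C)C)[C@H]2CC1=O
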